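**Retrosynthetic overview**

Neolignan numbering: C7 is the carbinol carbon on ring A (3,4,5-trimethoxyphenyl), C8 carries the ether oxygen to ring B (4-allyl-2,6-dimethoxyphenyl), and C9 is the CH2OAc carbon.
The route rests on the threo C7/C8 pair: with C9 raised to the carboxyl level and joined to the C7 oxygen, it becomes a cis-3-aryloxy-4-aryl-oxetan-2-one (C8 = lactone C3, C7 = lactone C4).
Disconnections: C9 acetate to the 7,9-diol; diol to the β-lactone by hydride opening; β-lactone to the ring B aryloxyacetyl chloride and the ring A aldehyde by a catalytic asymmetric ketene–aldehyde [2+2] (C7–C8 and O7–C9 bonds); acid chloride to the ring B phenol and a bromoacetate.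
Ring order: rings A and B are bought; the oxetanone is the only ring made (step 4) and is opened again in step 5.

Key step: step 4

Assumption: the sense of induction of the quinidine-derived catalyst is taken to carry over from alkylketenes to the aryloxyketene; if the first run gives the mirror-image lactone (checked at the diol stage by Mosher ester analysis at C7), O-trimethylsilylquinine replaces O-trimethylsilylquinidine with nothing else changed.

**Route**

Step 1
Reactants: 1 4-allyl-2,6-dimethoxyphenol; 2 ethyl bromoacetate
Product: 3 ethyl (4-allyl-2,6-dimethoxyphenoxy)acetate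
Conditions: K2CO3, acetone, reflux
Reagents that add atoms: none
Why: Williamson ether synthesis, in which the phenoxide displaces bromide from the activated α-bromo ester by SN2 and the mild carbonate base leaves the allyl double bond where it is.

Step 2
Reactants: 3 ethyl (4-allyl-2,6-dimethoxyphenoxy)acetate
Product: 4 (4-allyl-2,6-dimethoxyphenoxy)acetic acid
Conditions: LiOH·H2O, THF/H2O, rt; then 1 M HCl
Reagents that add atoms: lithium hydroxide, [Li+].[OH-]
Why: Ester saponification by acyl–oxygen cleavage, which at room temperature is far too mild to move the allyl double bond into conjugation with ring B.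

Step 3
Reactants: 4 (4-allyl-2,6-dimethoxyphenoxy)acetic acid
Product: 5 (4-allyl-2,6-dimethoxyphenoxy)acetyl chloride
Conditions: (COCl)2, DMF (cat.), CH2Cl2, 0 °C to rt; evaporate, use crude
Reagents that add atoms: oxalyl chloride, O=C(Cl)C(Cl)=O
Why: Acid chloride formation through the catalytic Vilsmeier-type chloroiminium species, with only gaseous by-products and no effect on the aryl ethers or the terminal alkene.

Step 4
Reactants: 5 (4-allyl-2,6-dimethoxyphenoxy)acetyl chloride; 6 3,4,5-trimethoxybenzaldehyde
Product: 8 cis-(3S,4R)-3-(4-allyl-2,6-dimethoxyphenoxy)-4-(3,4,5-trimethoxyphenyl)oxetan-2-one, via (4-allyl-2,6-dimethoxyphenoxy)ketene 7 (not isolated)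
Conditions: O-trimethylsilylquinidine (10 mol%), LiClO4 (2 equiv), iPr2NEt (2.5 equiv), CH2Cl2/Et2O, −78 °C; 5 (2 equiv) added slowly; quick filtration through silica, used at once
Reagents that add atoms: none
Why: iPr2NEt dehydrochlorinates 5 to ketene 7, the quinuclidine nitrogen of the silylated alkaloid adds to the ketene carbonyl carbon on the side away from the aryloxy group to give a Z-ammonium enolate, this enolate attacks the LiClO4-activated carbonyl of 6 in a closed, lithium-bridged transition state (C7–C8 bond), and the lithium aldolate oxygen then displaces the catalyst from the acylammonium carbon (O7–C9 bond). The closest known reaction type is the cinchona alkaloid and lithium perchlorate catalysed acyl halide–aldehyde cyclocondensation (formal ketene–aldehyde [2+2], aldol-lactonisation) that gives cis-3,4-disubstituted β-lactones, and aryloxyketenes are established partners of the same alkaloids in asymmetric Staudinger β-lactam synthesis. The oxetan-2-one closes by 4-exo-trig acyl substitution. C8 (lactone C3) is set by the alkaloid, whose quinoline and silyl ether block one face of the enolate, and C7 (lactone C4) is set relative to it by the closed transition state, which places the aldehyde aryl group cis to the aryloxy group; cis corresponds to the threo diol. The step needs enantiofacial control, cis selectivity and cross-reaction in preference to ketene dimerisation: the monosubstituted ketene can give only one enolate geometry, 6 cannot enolise and is about as electrophilic as benzaldehyde (its 4-methoxy group is twisted out of conjugation by its neighbours while the 3- and 5-methoxy groups withdraw inductively), iPr2NEt is too hindered to form a competing achiral enolate, and slow addition keeps the ketene concentration low.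

Step 5
Reactants: 8 cis-(3S,4R)-3-(4-allyl-2,6-dimethoxyphenoxy)-4-(3,4,5-trimethoxyphenyl)oxetan-2-one
Product: 10 (1R,2R)-2-(4-allyl-2,6-dimethoxyphenoxy)-1-(3,4,5-trimethoxyphenyl)propane-1,3-diol, via hydroxy aldehyde 9 (not isolated)
Conditions: LiBH4 (excess), THF, 0 °C; then H2O
Reagents that add atoms: none
Why: Hydride reduction of a β-lactone by acyl–oxygen cleavage, in which the strained lactone opens to the alkoxide–aldehyde 9 that is reduced at once to the primary alcohol, so no bond at C7 or C8 is broken, both centres are retained (the descriptor at C8 changes only through CIP priorities) and the isolated alkene is not touched.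

Step 6
Reactants: 10 (1R,2R)-2-(4-allyl-2,6-dimethoxyphenoxy)-1-(3,4,5-trimethoxyphenyl)propane-1,3-diol
Product: 11 (2R,3R)-2-(4-allyl-2,6-dimethoxyphenoxy)-3-hydroxy-3-(3,4,5-trimethoxyphenyl)propyl acetate
Conditions: AcCl (1.1 equiv), 2,4,6-collidine, CH2Cl2, −78 °C
Reagents that add atoms: acetyl chloride, CC(Cl)=O
Why: Chemoselective acylation of a primary in the presence of a secondary alcohol, in which the hindered base and low temperature let the unhindered C9 hydroxyl react much faster than the benzylic C7 hydroxyl, which is flanked by ring A and the bulky ring B ether.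

**Compound list**

1 | 4-allyl-2,6-dimethoxyphenol | C=CCc1cc(OC)c(O)c(OC)c1 | starting material
2 | ethyl bromoacetate | CCOC(=O)CBr | starting material
3 | ethyl (4-allyl-2,6-dimethoxyphenoxy)acetate | C=CCc1cc(OC)c(OCC(=O)OCC)c(OC)c1 | intermediate
4 | (4-allyl-2,6-dimethoxyphenoxy)acetic acid | C=CCc1cc(OC)c(OCC(=O)O)c(OC)c1 | intermediate
5 | (4-allyl-2,6-dimethoxyphenoxy)acetyl chloride | C=CCc1cc(OC)c(OCC(Cl)=O)c(OC)c1 | intermediate
6 | 3,4,5-trimethoxybenzaldehyde | COc1cc(C=O)cc(OC)c1OC | starting material
7 | (4-allyl-2,6-dimethoxyphenoxy)ketene | C=CCc1cc(OC)c(OC=C=O)c(OC)c1 | intermediate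
8 | cis-(3S,4R)-3-(4-allyl-2,6-dimethoxyphenoxy)-4-(3,4,5-trimethoxyphenyl)oxetan-2-one | C=CCc1cc(OC)c(O[C@H](C3=O)[C@H](O3)c2cc(OC)c(OC)c(OC)c2)c(OC)c1 | intermediate
9 | (2S,3R)-2-(4-allyl-2,6-dimethoxyphenoxy)-3-hydroxy-3-(3,4,5-trimethoxyphenyl)propanal (present as its lithium alkoxide) | C=CCc1cc(OC)c(O[C@H](C=O)[C@H](O)c2cc(OC)c(OC)c(OC)c2)c(OC)c1 | intermediate
10 | (1R,2R)-2-(4-allyl-2,6-dimethoxyphenoxy)-1-(3,4,5-trimethoxyphenyl)propane-1,3-diol (threo) | C=CCc1cc(OC)c(O[C@H](CO)[C@H](O)c2cc(OC)c(OC)c(OC)c2)c(OC)c1 | intermediate
11 | (2R,3R)-2-(4-allyl-2,6-dimethoxyphenoxy)-3-hydroxy-3-(3,4,5-trimethoxyphenyl)propyl acetate (7R,8R, threo) | C=CCc1cc(OC)c(O[C@H](COC(C)=O)[C@H](O)c2cc(OC)c(OC)c(OC)c2)c(OC)c1 | target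

**Step count**

Total steps: 6. Longest linear sequence: 6 steps (1 → 3 → 4 → 5 → 8 → 10 → 11); aldehyde 6 enters at step 4.

**Steps most likely to fail**

1. Step 4. Three processes threaten it:
   - The aryloxyketene may dimerise or oligomerise faster than it is captured by the aldehyde.
   - Lithium may bind to the ether and ortho-methoxy oxygens of ring B and loosen the closed transition state, which would erode cis selectivity or enantiofacial control.
   - The 4-aryl lactone may lose CO2 or ionise at C7 during handling.

   Fallback, setting out from 5 and coming back at 10: an auxiliary-controlled Evans syn glycolate aldol. Lithiated (S)-4-benzyl-2-oxazolidinone (n-BuLi, THF, −78 °C) is acylated with 5 to give (S)-4-benzyl-3-[(4-allyl-2,6-dimethoxyphenoxy)acetyl]oxazolidin-2-one F1. Its Z-boron enolate (Bu2BOTf, iPr2NEt, CH2Cl2, −78 °C) should add to aldehyde 6 through a chair transition state to give the syn aldol imide (4S)-4-benzyl-3-[(2S,3R)-2-(4-allyl-2,6-dimethoxyphenoxy)-3-hydroxy-3-(3,4,5-trimethoxyphenyl)propanoyl]oxazolidin-2-one F2 after a pH 7 buffer/MeOH work-up. The syn relationship of aryloxy and hydroxyl is the threo arrangement. LiBH4 (THF, 1 equiv H2O, 0 °C) then removes the auxiliary reductively and should give diol 10 directly, so lactone 8 is bypassed.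

2. Step 5. The lithium alkoxide–aldehyde formed after the first hydride transfer may undergo retro-aldol cleavage or epimerise at C8 before the second hydride arrives.

   Fallback, setting out from 8 and coming back at 10: acyl transfer is separated from reduction. Lactone 8 is opened with MeOH and catalytic DMAP (0 °C to rt) to methyl (2S,3R)-2-(4-allyl-2,6-dimethoxyphenoxy)-3-hydroxy-3-(3,4,5-trimethoxyphenyl)propanoate F3. In this ester the C7 hydroxyl is protonated and cannot trigger fragmentation. The activated α-aryloxy ester is then reduced with NaBH4 in THF/MeOH (0 °C to rt) to diol 10.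

3. Step 6. The benzylic C7 hydroxyl may be acetylated as well, or the acetyl group may migrate between the 1,3-related oxygens during purification.

   Fallback, setting out from 10 and coming back at 11: enzymatic transesterification with immobilised Candida antarctica lipase B and vinyl acetate in tert-butyl methyl ether at 30 °C. The enzyme should acylate only the unhindered primary hydroxyl under neutral conditions. No new compound lies on this path (F0).

**Further compounds**

F1 | step 4 | (S)-4-benzyl-3-[(4-allyl-2,6-dimethoxyphenoxy)acetyl]oxazolidin-2-one | C=CCc1cc(OC)c(OCC(=O)N2[C@@H](Cc3ccccc3)COC2=O)c(OC)c1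
F2 | step 4 | (4S)-4-benzyl-3-[(2S,3R)-2-(4-allyl-2,6-dimethoxyphenoxy)-3-hydroxy-3-(3,4,5-trimethoxyphenyl)propanoyl]oxazolidin-2-one | C=CCc1cc(OC)c(O[C@H](C(=O)N2[C@@H](Cc3ccccc3)COC2=O)[C@H](O)c4cc(OC)c(OC)c(OC)c4)c(OC)c1
F3 | step 5 | methyl (2S,3R)-2-(4-allyl-2,6-dimethoxyphenoxy)-3-hydroxy-3-(3,4,5-trimethoxyphenyl)propanoate | C=CCc1cc(OC)c(O[C@H](C(=O)OC)[C@H](O)c2cc(OC)c(OC)c(OC)c2)c(OC)c1
F0 | step 6 | none | none
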